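Assumption: the target SMILES is read as (4S,5R,6S,8R,9R,10S,13R) in labdane numbering (C19 = lactone C=O), i.e. trans-decalin with 10β-Me, 5α-H, 4β-C19 lactonised to 6β-O, 8β-OAc/8α-Me, 9β-O/9α-C11; compounds 3 and 10 are taken as catalogue chemicals.

**Retrosynthetic overview**
1. C13–O9 bond last: chiral-selenium etherification of a 2,5-dihydrofuran alkene by the 9β-OH (spiro-THF), then selenoxide elimination to the enol ether.
2. Ring-B oxygens: 9-OH-directed syn-dihydroxylation of C7=C8, orthoester opening to the axial 8β-acetate, oxidation at C7.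
3. C9–C11 bond: organocerium addition of the dihydrofuranylethyl unit to a C9 enone, anti to the 10β-methyl.
4. γ-Lactone: C6 reduction and lactonisation of a keto acid released by Pd/formate from a CO2-bridged cycloadduct.
5. Core: enantioselective Diels–Alder of symmetric 2,6-dimethylbenzoquinone (from 2,6-xylenol) with 3-methyl-2-pyrone, CO2 bridge retained. Ring order: B (from the arene) → A plus bridging lactone → γ-lactone → spiro-THF; the dihydrofuran is pre-formed by enyne metathesis.

**Route**

Step 1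
Reactants: 1 2,6-dimethylphenol
Product: 2 2,6-dimethyl-1,4-benzoquinone
Conditions: O2 (1 atm), Co(salen) (5 mol%), DMF, 25 °C
Reagents that add atoms: dioxygen O=O
Why: Co(salen)-catalysed aerobic para-oxidation of a 2,6-dialkylphenol (phenoxyl radical captured by O2 at the free para position) is the standard dearomatising route to the symmetric quinone; no stereocentre.

Step 2
Reactants: 2 2,6-dimethyl-1,4-benzoquinone (1.5 equiv); 3 3-methyl-2H-pyran-2-one
Product: 4 endo cycloadduct: cis-fused 8,10β-dimethyl-decal-7-ene-6,9-dione (5β-H) whose ring A is a C2=C3 cyclohexene bridged on the β-face from C4 (4α-Me) to C1 by C19(=O)–O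
Conditions: (R)-o-tolyl-CBS-oxazaborolidinium triflimide (20 mol%), CH2Cl2, −20 → 20 °C, 10 kbar
Reagents that add atoms: none
Why: Proposed new method: the cationic oxazaborolidinium binds the unhindered C4=O of 2 next to one α-C–H and so selects one of the two homotopic C(H)=C(Me) bonds and one face; the activated Me-bearing β-carbon pairs with C6 of the pyrone (larger HOMO coefficient in 3-substituted 2-pyrones, and the only pairing that avoids adjacent quaternary centres), and endo approach puts the CO2 bridge syn to the angular methyl, so this Diels–Alder reaction sets C4, C10 and (after step 3) C5; closest known chemistry is the Corey oxazaborolidinium-catalysed Diels–Alder reaction of alkylbenzoquinones and the high-pressure/Lewis-acid Diels–Alder reaction of 3-substituted 2-pyrones with retention of CO2; the catalyst antipode is used if the sense of induction proves opposite.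

Step 3
Reactants: 4 endo cycloadduct
Product: 6 trans-keto acid (6,9-dioxo-11,12,13,14,15,16-hexanorlabda-2,7-dien-19-oic acid; 4β-CO2H, 5α-H, 10β-Me), via cis-keto acid 5 (not isolated)
Conditions: Pd(PPh3)4 (5 mol%), HCO2H, Et3N, THF, 40 °C; then DBU, 25 °C; H3O+ work-up
Reagents that add atoms: none
Why: Tsuji–Trost ionisation of the strained allylic lactone C1–O and formate reduction of the π-allyl (no β-hydrogen on C4 or C10) frees the C19 acid, and DBU epimerises C5 (α to C6=O) to the trans-decalin, the isomer in which the axial acid can close onto C6=O as a pseudo-acid; any Δ1 alkene isomer converges in step 5.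

Step 4
Reactants: 6 trans-keto acid
Product: 8 9-oxo-11,12,13,14,15,16-hexanorlabda-2,7-dien-19,6β-olide, via hydroxy acid 7 (not isolated)
Conditions: NaBH4 (1.1 equiv), CeCl3·7H2O, MeOH, −78 °C; then 1 M HCl, 25 °C
Reagents that add atoms: none
Why: Luche 1,2-reduction takes the less hindered C6 carbonyl (C9 is flanked by quaternary C10 and C8–Me) from the α-face, anti to the axial 4β-carboxylate and 10β-methyl, giving the axial 6β-alcohol (C6 R), which lactonises with the 1,3-diaxial acid on acidification.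

Step 5
Reactants: 8 dienone lactone
Product: 9 9-oxo-11,12,13,14,15,16-hexanorlabd-7-en-19,6β-olide
Conditions: H2 (3 atm), RhCl(PPh3)3 (5 mol%), PhH/EtOH, 40 °C
Reagents that add atoms: none
Why: Wilkinson hydrogenation reduces the cis-disubstituted ring-A alkene and leaves the trisubstituted conjugated C7=C8 bond and the allylic C6–O bond intact.

Step 6
Reactants: 10 allyl propargyl ether
Product: 11 3-vinyl-2,5-dihydrofuran
Conditions: Grubbs I (3 mol%), ethylene (1 atm), CH2Cl2, 25 °C
Reagents that add atoms: none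
Why: Ring-closing enyne metathesis (Mori conditions) isomerises the 1,6-enyne to the cyclic 1,3-diene; no stereocentre.

Step 7
Reactants: 11 3-vinyl-2,5-dihydrofuran
Product: 13 3-(2-iodoethyl)-2,5-dihydrofuran, via trialkylborane 12 (not isolated)
Conditions: Sia2BH (from BH3·THF and 2-methylbut-2-ene), THF, 0 °C; then NaOMe, I2, MeOH, 0 → 25 °C
Reagents that add atoms: iodine II
Why: Brown hydroboration with the bulky dialkylborane puts boron on the terminal vinyl carbon only, and base-induced iodinolysis cleaves the primary C–B bond to the primary iodide.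

Step 8
Reactants: 13 3-(2-iodoethyl)-2,5-dihydrofuran; 9 enone lactone
Product: 16 15,16-epoxy-9β-hydroxylabda-7,13-dien-19,6β-olide (C11 side chain 9α), via alkyllithium 14 (not isolated), via organocerium 15 (not isolated)
Conditions: t-BuLi (2 equiv), Et2O, −78 °C; CeCl3, THF, −78 °C; then 9, −78 → −40 °C; H2O
Reagents that add atoms: none
Why: I/Li exchange and transmetalation give a weakly basic organocerium (Imamoto) that adds 1,2 to the hindered enone without enolisation or lactone attack, from the α-face anti to the axial 10β-methyl, which sets C9 (S: 9β-OH, 9α-chain).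

Step 9
Reactants: 16 tertiary allylic alcohol
Product: 18 15,16-epoxy-7β,8β,9β-trihydroxylabd-13-en-19,6β-olide (8α-Me), via osmate ester 17 (not isolated)
Conditions: OsO4 (1.05 equiv), TMEDA, CH2Cl2, −78 °C; then aq. Na2SO3, THF, 60 °C
Reagents that add atoms: osmium tetroxide O=[Os](=O)(=O)=O
Why: Donohoe hydrogen-bond-directed dihydroxylation delivers OsO4·TMEDA syn to the allylic 9β-OH (the α-face is also shielded by the pseudoaxial C11 chain), which sets C8 (β-O, α-Me) and C7, while the undirected side-chain alkene reacts more slowly at −78 °C with one equivalent.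

Step 10
Reactants: 18 triol
Product: 20 8β-acetoxy-15,16-epoxy-7β,9β-dihydroxylabd-13-en-19,6β-olide, via cyclic orthoacetate 19 (not isolated)
Conditions: MeC(OMe)3, PPTS (cat.), CH2Cl2, 25 °C; then AcOH/H2O 4:1, 0 °C
Reagents that add atoms: trimethyl orthoacetate COC(C)(OC)OC; water O
Why: The cis 7β,8β-diol closes to a cyclic orthoester (the secondary OH exchanges first), and kinetic hydrolysis leaves the ester on the axial, tertiary oxygen (King–Allbutt rule), which installs the 8β-acetate without acylating a hindered tertiary alcohol.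

Step 11
Reactants: 20 hydroxy acetate
Product: 21 8β-acetoxy-15,16-epoxy-9β-hydroxy-7-oxolabd-13-en-19,6β-olide
Conditions: IBX, DMSO, 25–40 °C
Reagents that add atoms: none
Why: IBX oxidises the only secondary alcohol to the ketone without glycol cleavage or acyl migration; the tertiary alcohol, acetate, lactone and alkene are inert.

Step 12
Reactants: 21 keto acetate
Product: 24 target, 8β-acetoxy-9β,13:15,16-diepoxy-7-oxolabd-14-en-19,6β-olide (13R), via selenide 22 (not isolated), via selenoxide 23 (not isolated)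
Conditions: (S,S)-bis[2-(1-methoxyethyl)phenyl] diselenide (0.6 equiv), Br2; AgOTf, CH2Cl2/Et2O, −78 °C; then 21, 2,6-di-tert-butylpyridine, −78 °C; then H2O2, pyridine, THF, 0 → 25 °C
Reagents that add atoms: none
Why: Asymmetric selenoetherification: the chiral ArSe+ forms a seleniranium ion on the dihydrofuran alkene and the 9β-OH opens it at the tertiary C13 (5-exo, Markovnikov, anti), so the reagent and not the pseudo-symmetric core sets C13 (R); selenoxide syn-elimination can then only run toward C15 (C13 is quaternary) and gives the enol ether under buffered, acid-free conditions.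

**Compound list**
1 | 2,6-dimethylphenol | Cc1cccc(C)c1O | starting material
2 | 2,6-dimethyl-1,4-benzoquinone | CC1=CC(=O)C=C(C)C1=O | intermediate
3 | 3-methyl-2H-pyran-2-one | CC1=CC=COC1=O | starting material
4 | endo cycloadduct (cis-fused, 5β-H, 10β-Me; β-face C19(=O)–O bridge C4→C1; C2=C3) | CC1=CC(=O)[C@@H]2[C@]3(C)C=C[C@@H](OC3=O)[C@]2(C)C1=O | intermediate
5 | cis-keto acid (5β-H; 4β-CO2H, 4α-Me, 10β-Me; Δ2,Δ7; 6,9-dione) | CC1=CC(=O)[C@@H]2[C@@](C)(C(=O)O)C=CC[C@]2(C)C1=O | intermediate
6 | trans-keto acid (5α-H epimer of 5) | CC1=CC(=O)[C@H]2[C@@](C)(C(=O)O)C=CC[C@]2(C)C1=O | intermediate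
7 | 6β-hydroxy-9-oxo acid | CC1=C[C@@H](O)[C@H]2[C@@](C)(C(=O)O)C=CC[C@]2(C)C1=O | intermediate
8 | 9-oxo-hexanorlabda-2,7-dien-19,6β-olide | CC1=C[C@H]2OC(=O)[C@@]3(C)C=CC[C@@](C)([C@@H]23)C1=O | intermediate
9 | 9-oxo-hexanorlabd-7-en-19,6β-olide | CC1=C[C@H]2OC(=O)[C@@]3(C)CCC[C@@](C)([C@@H]23)C1=O | intermediate
10 | allyl propargyl ether | C#CCOCC=C | starting material
11 | 3-vinyl-2,5-dihydrofuran | C=CC1=CCOC1 | intermediate
12 | [2-(2,5-dihydrofuran-3-yl)ethyl]bis(3-methylbutan-2-yl)borane | CC(C)C(C)B(CCC1=CCOC1)C(C)C(C)C | intermediate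
13 | 3-(2-iodoethyl)-2,5-dihydrofuran | ICCC1=CCOC1 | intermediate
14 | 2-(2,5-dihydrofuran-3-yl)ethyllithium | [Li]CCC1=CCOC1 | intermediate
15 | dichloro[2-(2,5-dihydrofuran-3-yl)ethyl]cerium | Cl[Ce](Cl)CCC1=CCOC1 | intermediate
16 | 15,16-epoxy-9β-hydroxylabda-7,13-dien-19,6β-olide (9α side chain) | CC1=C[C@H]2OC(=O)[C@@]3(C)CCC[C@@](C)([C@@H]23)[C@]1(O)CCC4=CCOC4 | intermediate
17 | 7β,8β-osmate(VI) ester·TMEDA of 16 | C[N+]1(C)CC[N+](C)(C)[Os-2]12(=O)(=O)O[C@H]3[C@H]4OC(=O)[C@@]5(C)CCC[C@@](C)([C@@H]45)[C@](O)(CCC6=CCOC6)[C@@]3(C)O2 | intermediate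
18 | 15,16-epoxy-7β,8β,9β-trihydroxylabd-13-en-19,6β-olide | O[C@@]1(C)[C@@H](O)[C@H]2OC(=O)[C@@]3(C)CCC[C@@](C)([C@@H]23)[C@]1(O)CCC4=CCOC4 | intermediate
19 | 7β,8β-O-(1-methoxyethylidene) orthoester of 18 | COC1(C)O[C@H]2[C@H]3OC(=O)[C@@]4(C)CCC[C@@](C)([C@@H]34)[C@](O)(CCC5=CCOC5)[C@@]2(C)O1 | intermediate
20 | 8β-acetoxy-15,16-epoxy-7β,9β-dihydroxylabd-13-en-19,6β-olide | CC(=O)O[C@@]1(C)[C@@H](O)[C@H]2OC(=O)[C@@]3(C)CCC[C@@](C)([C@@H]23)[C@]1(O)CCC4=CCOC4 | intermediate
21 | 8β-acetoxy-15,16-epoxy-9β-hydroxy-7-oxolabd-13-en-19,6β-olide | CC(=O)O[C@@]1(C)C(=O)[C@H]2OC(=O)[C@@]3(C)CCC[C@@](C)([C@@H]23)[C@]1(O)CCC4=CCOC4 | intermediate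
22 | 14-{2-[(1S)-1-methoxyethyl]phenylseleno} spiro-ether (13S; Se trans to O9) | CC(=O)O[C@@]1(C)C(=O)[C@H]2OC(=O)[C@@]3(C)CCC[C@@](C)([C@@H]23)[C@]12CC[C@]1([C@@H]([Se]c4ccccc4[C@H](C)OC)COC1)O2 | intermediate
23 | selenoxide of 22 | CC(=O)O[C@@]1(C)C(=O)[C@H]2OC(=O)[C@@]3(C)CCC[C@@](C)([C@@H]23)[C@]12CC[C@]1([C@@H]([Se](=O)c4ccccc4[C@H](C)OC)COC1)O2 | intermediate
24 | CNP0155227.1, 8β-acetoxy-9β,13:15,16-diepoxy-7-oxolabd-14-en-19,6β-olide | CC(=O)O[C@@]1(C)C(=O)[C@H]2OC(=O)[C@@]3(C)CCC[C@@](C)([C@@H]23)[C@]12CC[C@]1(C=COC1)O2 | target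

**Step count:** 12 steps in total; longest linear sequence 10 steps (1–5, 8–12).

**Three steps most likely to fail**

Step 2 (pyrone–quinone cycloaddition). The pyrone may be too poor a diene for the chiral Lewis acid to turn over, or ee, endo or regio control may be low. Fallback, setting out from 2 and 3 and coming back at 6: the cycloaddition is run without chiral control (ZnBr2, CH2Cl2, 12–15 kbar, 30 °C), which gives 4 together with the enantiomeric adduct F1. Step 3 on this material gives 6 and the enantiomeric trans-keto acid F2. Classical resolution with 1-phenylethylamine crystallises the 1-phenylethylammonium salt of 6 F3 (the amine enantiomer is chosen so that this salt is the less soluble one), and acidification returns 6.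

Step 9 (directed dihydroxylation). The side-chain alkene may compete, or the 10β-methyl and 6β-oxygen may block the β-face. Fallback, setting out from 16 and coming back at 21: VO(acac)2/t-BuOOH (1.1 equiv) epoxidises only the allylic C7=C8 bond syn to the 9β-alkoxide, giving the 7β,8β-epoxy-9β-alcohol F4. Ti(OiPr)4/PhCO2H opens the epoxide at C7 (trans-diaxial, distal to the carbinol) to the 7α-benzoate 8β,9β-diol F5. K2CO3/MeOH gives the 7α,8β,9β-triol F6, and IBX gives the 8β,9β-dihydroxy-7-ketone F7. Ac2O with catalytic Sc(OTf)3 at −20 °C acetylates the 8β-hydroxyl (the 9β-OH lies between two fully substituted carbons) and rejoins the route at 21.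

Step 12 (C13 control in the selenoetherification). The two flanks of C9 are nearly equivalent, so all selectivity rests on the chiral selenium reagent; its sense is checked on the first run and the (R,R)-diselenide is used if it is mismatched. Fallback, setting out from 21 and coming back at 24: catalyst-controlled Shi epoxidation of the dihydrofuran alkene (L-fructose-derived ketone, Oxone, pH 10.5, 0 °C) gives the 13,14-epoxide F8. Catalytic CSA triggers 5-exo opening at the tertiary C13 by the 9β-OH with inversion to the 14-hydroxy spiro-ether F9. MsCl/Et3N gives the 14-mesylate F10, and DBU (toluene, 80 °C) eliminates toward C15, the only β-hydrogens, to give 24.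

**Further compounds**
F1 | step 2 | enantiomeric adduct (ent-4) | CC1=CC(=O)[C@H]2[C@@]3(C)C=C[C@H](OC3=O)[C@@]2(C)C1=O
F2 | step 2 | enantiomeric trans-keto acid (ent-6) | CC1=CC(=O)[C@@H]2[C@](C)(C(=O)O)C=CC[C@@]2(C)C1=O
F3 | step 2 | 1-phenylethylammonium salt of 6 (single amine enantiomer, drawn without its configuration) | CC1=CC(=O)[C@H]2[C@@](C)(C(=O)[O-])C=CC[C@]2(C)C1=O.CC([NH3+])c1ccccc1
F4 | step 9 | 7β,8β-epoxy-9β-alcohol | C[C@]12O[C@H]1[C@H]3OC(=O)[C@@]4(C)CCC[C@@](C)([C@@H]34)[C@]2(O)CCC5=CCOC5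
F5 | step 9 | 7α-benzoate 8β,9β-diol | O[C@@]1(C)[C@H](OC(=O)c4ccccc4)[C@H]2OC(=O)[C@@]3(C)CCC[C@@](C)([C@@H]23)[C@]1(O)CCC4=CCOC4
F6 | step 9 | 7α,8β,9β-triol | O[C@@]1(C)[C@H](O)[C@H]2OC(=O)[C@@]3(C)CCC[C@@](C)([C@@H]23)[C@]1(O)CCC4=CCOC4
F7 | step 9 | 8β,9β-dihydroxy-7-ketone | O[C@@]1(C)C(=O)[C@H]2OC(=O)[C@@]3(C)CCC[C@@](C)([C@@H]23)[C@]1(O)CCC4=CCOC4
F8 | step 12 | 13,14-epoxide of 21 | CC(=O)O[C@@]1(C)C(=O)[C@H]2OC(=O)[C@@]3(C)CCC[C@@](C)([C@@H]23)[C@]1(O)CC[C@]45O[C@H]4COC5
F9 | step 12 | 14-hydroxy spiro-ether | CC(=O)O[C@@]1(C)C(=O)[C@H]2OC(=O)[C@@]3(C)CCC[C@@](C)([C@@H]23)[C@]12CC[C@]1([C@@H](O)COC1)O2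
F10 | step 12 | 14-mesylate | CC(=O)O[C@@]1(C)C(=O)[C@H]2OC(=O)[C@@]3(C)CCC[C@@](C)([C@@H]23)[C@]12CC[C@]1([C@@H](OS(C)(=O)=O)COC1)O2
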